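Flavan numbering is used throughout. Atoms of the 2,3-trans half carry a prime, atoms of the all-cis half do not.

## Analysis of the target

The target is a dimer of two 7,8,4'-trihydroxyflavan-3,4-diol units in which one oxygen joins C4 of one chroman to C4' of the other. Each chroman carries a 4-hydroxyphenyl ring at C2 and a pyrogallol-type ring A. There are six stereocentres: the unprimed half is all-cis (2R,3R,4R) and the primed half is 2,3-trans-3,4-cis (2S,3R,4R). The halves are alike at C3 and C4 and differ only at C2, so the molecule has no symmetry that a synthesis could use. The bridging oxygen sits on two secondary carbons that are benzylic to oxygen-rich rings (O7 para, O1 ortho), so the ether ionises under acid; C2 and C2' are 4-oxybenzylic ethers, and the free pyrogallol rings are oxidised in air, above all under base. The main difficulty is the C4–O–C4' bond. A flavan C4 cation is attacked trans to its 3-oxygen, while both halves are 3,4-cis, and an SN2 reaction between two secondary benzylic centres is not available. The all-cis ring is in addition the less stable 2,3-arrangement and has to be set kinetically. The strategy rests on one feature: C3' lies between the ether carbon C4' and the 4-hydroxybenzylic carbon C2'. The primed pyran ring can therefore be grown onto the bridging oxygen, with C3' as the carbonyl carbon of an alpha-alkoxy aldehyde whose alkoxy group is the whole all-cis half and C2' as a 4-oxybenzyl carbanion equivalent. C2' is forgiving because trans is its stable configuration.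

## Retrosynthetic reasoning

Target 30 is traced to its hepta-O-benzyl ether 29. All six phenols and O3 stay masked until the last step, so the air-sensitive polyphenol appears only once, and one hydrogenolysis removes all seven groups.

In 29 the O1'–C2' bond is cut. This opens the primed pyran ring to epoxide 27, a trans oxirane across C2' and C3' with O1' held as an aryl silyl ether. The cut is made here because C2' is a 4-oxybenzylic carbon: once the phenol is freed (28), mild acid opens the oxirane at C2' in the 6-endo sense, and both an inversion path and a cationic path end in the 2,3-trans ring.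

In 27 the C2'–C3' bond and the oxirane C2'–O bond are cut together. This gives aldehyde 23, which already carries the complete all-cis half on its alpha-oxygen, and sulfonium salt 25, used as its ylide 26. The gain is that the bridging ether exists before the second ring is built, so no substitution at a flavan C4 is ever needed. The forward reaction has to add the ylide to one face of the formyl group under the control of C4' and must not epimerise C4'.

Aldehyde 23 is configurationally labile, so it is drawn back to the vinyl compound 21 and released only at the last moment by ozonolysis under neutral conditions. In 21 the C4'–O bond is cut to alcohol 13 and allylic carbonate 19. Alcohol 13 acts as the oxygen nucleophile, so C4 keeps its configuration. A branch-selective iridium-catalysed allylic etherification sets C4' under catalyst control. This pairing was preferred to a carbenoid O–H insertion followed by ester reduction because it needs no acid next to the ionisable 4-OH and no hydride reduction to reach the aldehyde.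

Carbonate 19 goes back through alcohol 18 and ester 17 to aldehyde 16, and from there through 15 to 14. In 14 the hydroxyl next to the formyl group is set apart from the other two by its hydrogen bond, so the silyl ether that will become O1' can be placed selectively.

In 13 the pattern 3-OBn/4-OH is reached from 12 and 11 by a protecting-group exchange. The all-cis C3 centre is set by reduction of ketone 10 with a bulky hydride. Ketone 10 comes from alcohol 9, and 9 from silyl enol ether 7 by hydroboration (through 8). That step keeps the C4 oxygen of flavanone 6, fixes C4 cis to the 2-aryl group and gives the 3-OH and the 4-oxygen in differentiated form.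

Flavanone 6 is cut at the C2–aryl bond to chromone 4 and boronic acid 5. An asymmetric conjugate addition sets C2, the only centre of this half that is not controlled by the ring. Chromone 4 is made from 2 (through 3), and 2 from 1.

Salt 25 is made from chloride 24 in one step.

## Alternatives that were turned down

Alternative 1: The trans half is cut at C4'–C4a' and O1'–C2'. In the forward step the magnesium phenoxide of A1 adds through its free ortho carbon to epoxy aldehyde A2, and the phenol oxygen then opens the oxirane at the benzylic carbon to give diol A3. In its favour, two bonds and the pyran ring form in one step from two small pieces, and magnesium chelation directs the attack to the ortho carbon. For building the trans half alone it is shorter than the chosen route and is the stronger plan on that point. Against it, A3 arrives as a free 3,4-diol and the bridging ether is still to be made. Attack of the 4-OH of A3 on a C4 cation of the other half would give a 3,4-trans link there, and attack of an alcohol such as 13 on the C4' cation of A3 would give a 3',4'-trans link. Both are wrong, and the two hydroxyls of A3 would also have to be told apart. The chosen strategy gives up the short ring synthesis and in return makes the C4'–O bond first, from 13 as nucleophile, and grows the ring afterwards.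

Alternative 2: The oxygen of dihydrofuran A4 becomes the bridging oxygen. Two asymmetric Heck arylations with aryl triflate A5, under a palladium catalyst with a chiral bisphosphine, form C4–C4a and C4'–C4a' and give A6. In its favour, the bridging oxygen and both benzylic ether centres are set in one catalytic operation from a cheap heterocycle. On the formation of the central ether this plan is stronger than the chosen one, which needs a separate etherification. Against it, A5 carries a bulky ortho-silyloxy group, and the second arylation has to compete with double-bond migration. After cleavage of the ring alkene of A6 the two arms on oxygen are identical, but the target needs a 2,3-cis ring on one arm and a 2,3-trans ring on the other. Epoxide opening gives the trans ring on both arms, so this plan suits a symmetric bis-trans dimer and leaves the all-cis half unsolved. The chosen strategy makes the all-cis ring first, by ketone reductions on a closed ring, and only then builds the trans ring on the bridging oxygen.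

Alternative 3: Both pyran rings are cut at O1–C8a and O1'–C8a'. The open-chain bis(aryl bromide) diol A7, with all six stereocentres in place, is closed twice by copper-catalysed O-arylation, with a phenanthroline ligand and a carbonate base, to give A8. In its favour, both ring closures run with retention and without an ionisable benzylic intermediate. The 2,3-cis ring is then no harder to close than the trans ring, and on that point this plan is cleaner than the chosen one. Against it, the difficulty is only moved: A7 still contains the bis-benzylic ether and needs six stereocentres set in an open chain without a ring to direct them. Its aryl bromides are flanked by two ortho substituents, its nucleophiles are hindered secondary benzylic alcohols, and the route would be long and linear. The chosen strategy offers ring-based control of five of the six centres and a convergent assembly.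

Key step: step 18

Assumption: where a chiral ligand or ketone catalyst is named, its hand is the one predicted by the accepted model for that catalyst family; if a test reaction on a simple model showed the opposite sense, the mirror-image catalyst would be used with no other change.

Remark: the silyl group on O1' is taken as triisopropylsilyl, which resists transfer to alkoxides in steps 15 and 18, and the ylide is made with a potassium base so that no chelating cation is present.

## Route

Step 1
Reactants: 1 1-(2,3,4-trihydroxyphenyl)ethanone (gallacetophenone)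
Product: 2 1-[3,4-bis(benzyloxy)-2-hydroxyphenyl]ethanone
Conditions: BnBr (2.1 equiv), K2CO3, acetone, reflux
Reagents that add atoms: benzyl bromide, BrCc1ccccc1
Why: Williamson etherification; the 2-OH is tied to the ketone by a hydrogen bond and is the least reactive, so two equivalents of halide take O3 and O4.

Step 2
Reactants: 2 1-[3,4-bis(benzyloxy)-2-hydroxyphenyl]ethanone
Product: 4 7,8-bis(benzyloxy)-4H-chromen-4-one, via enaminone 3 (not isolated)
Conditions: Me2NCH(OMe)2, toluene, 100 °C; then conc. HCl, CH2Cl2, rt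
Reagents that add atoms: N,N-dimethylformamide dimethyl acetal, COC(OC)N(C)C
Why: Condensation of the methyl ketone gives the enaminone, and acid closes the pyranone ring with loss of dimethylamine (the standard chromone synthesis from 2-hydroxyacetophenones).

Step 3
Reactants: 4 7,8-bis(benzyloxy)-4H-chromen-4-one; 5 [4-(benzyloxy)phenyl]boronic acid
Product: 6 (2S)-7,8-bis(benzyloxy)-2-[4-(benzyloxy)phenyl]chroman-4-one
Conditions: [Rh(OH)(cod)]2 (1.5 mol %), (S)-MeO-F12-BIPHEP (3.3 mol %), toluene/H2O, 40 °C
Reagents that add atoms: none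
Why: Hayashi–Miyaura rhodium-catalysed asymmetric 1,4-addition of an arylboronic acid to a chromone; the bisphosphine sets C2 in the arrangement that is named 2R once C3 carries oxygen. The base-free hydroxo complex avoids retro-oxa-Michael ring opening and so racemisation.

Step 4
Reactants: 6 (2S)-7,8-bis(benzyloxy)-2-[4-(benzyloxy)phenyl]chroman-4-one
Product: 7 {[(2S)-7,8-bis(benzyloxy)-2-[4-(benzyloxy)phenyl]-2H-chromen-4-yl]oxy}(tert-butyl)dimethylsilane
Conditions: t-BuMe2SiOTf, Et3N, CH2Cl2, 0 °C
Reagents that add atoms: tert-butyldimethylsilyl triflate, CC(C)(C)[Si](C)(C)OS(=O)(=O)C(F)(F)F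
Why: Soft enolisation with a silyl triflate and an amine gives the only possible enol ether (C3=C4) without a free enolate, so C2 is untouched.

Step 5
Reactants: 7 {[(2S)-7,8-bis(benzyloxy)-2-[4-(benzyloxy)phenyl]-2H-chromen-4-yl]oxy}(tert-butyl)dimethylsilane
Product: 9 (2R,3R,4R)-7,8-bis(benzyloxy)-2-[4-(benzyloxy)phenyl]-4-[(tert-butyldimethylsilyl)oxy]chroman-3-ol (2,3-trans-3,4-trans), via alkylborane 8 (not isolated)
Conditions: BH3·THF, THF, 0 °C → rt; then 30 % H2O2, aq NaOH (pH ca. 9), 0 °C
Reagents that add atoms: hydrogen peroxide, OO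
Why: Hydroboration–oxidation of a silyl enol ether puts boron on C3 (beta to oxygen) by syn addition on the face away from the 2-aryl group. After oxidation with retention the 3-OH is trans to the aryl group and the 4-silyloxy group is cis to it, which sets C4.

Step 6
Reactants: 9 (2R,3R,4R)-7,8-bis(benzyloxy)-2-[4-(benzyloxy)phenyl]-4-[(tert-butyldimethylsilyl)oxy]chroman-3-ol
Product: 10 (2R,4R)-7,8-bis(benzyloxy)-2-[4-(benzyloxy)phenyl]-4-[(tert-butyldimethylsilyl)oxy]chroman-3-one
Conditions: Dess–Martin periodinane, NaHCO3, CH2Cl2, 0 °C → rt; crude product used at once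
Reagents that add atoms: none
Why: Dess–Martin oxidation is neutral and fast, as in the known oxidation of 2,3-trans-flavan-3-ols to flavan-3-ones. The ketone is not purified on silica because C2 and C4 are both alpha to it.

Step 7
Reactants: 10 (2R,4R)-7,8-bis(benzyloxy)-2-[4-(benzyloxy)phenyl]-4-[(tert-butyldimethylsilyl)oxy]chroman-3-one
Product: 11 (2R,3S,4R)-7,8-bis(benzyloxy)-2-[4-(benzyloxy)phenyl]-4-[(tert-butyldimethylsilyl)oxy]chroman-3-ol (all-cis)
Conditions: LiBH(s-Bu)3, THF, −78 °C; AcOH quench at −78 °C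
Reagents that add atoms: none
Why: The bulky hydride attacks the C3 carbonyl from the equatorial side and gives the axial alcohol, cis to the equatorial 2-aryl and 4-silyloxy groups (the known 2,3-trans to 2,3-cis inversion of flavan-3-ols). The cold acidic quench prevents a 1,2-silyl shift in the alkoxide.

Step 8
Reactants: 11 (2R,3S,4R)-7,8-bis(benzyloxy)-2-[4-(benzyloxy)phenyl]-4-[(tert-butyldimethylsilyl)oxy]chroman-3-ol
Product: 12 tert-butyl{[(2R,3S,4R)-3,7,8-tris(benzyloxy)-2-[4-(benzyloxy)phenyl]chroman-4-yl]oxy}dimethylsilane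
Conditions: 2-benzyloxy-1-methylpyridinium triflate, MgO, PhCF3, 85 °C
Reagents that add atoms: 2-benzyloxy-1-methylpyridinium triflate, C[n+]1ccccc1OCc1ccccc1.[O-]S(=O)(=O)C(F)(F)F
Why: Dudley benzylation transfers benzyl under neutral conditions. It is chosen because an alkoxide at O3 would draw the cis silyl group over from O4.

Step 9
Reactants: 12 tert-butyl{[(2R,3S,4R)-3,7,8-tris(benzyloxy)-2-[4-(benzyloxy)phenyl]chroman-4-yl]oxy}dimethylsilane
Product: 13 (2R,3R,4R)-3,7,8-tris(benzyloxy)-2-[4-(benzyloxy)phenyl]chroman-4-ol (all-cis)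
Conditions: Bu4NF, THF, 0 °C → rt
Reagents that add atoms: none
Why: Fluoride cleaves the Si–O bond only, so the 4-OH is freed with every stereocentre unchanged.

Step 10
Reactants: 14 2,3,4-trihydroxybenzaldehyde
Product: 15 3,4-bis(benzyloxy)-2-hydroxybenzaldehyde
Conditions: BnBr (2.1 equiv), K2CO3, DMF, rt
Reagents that add atoms: benzyl bromide, BrCc1ccccc1
Why: Williamson etherification; as in step 1, the hydroxyl hydrogen-bonded to the carbonyl group stays free.

Step 11
Reactants: 15 3,4-bis(benzyloxy)-2-hydroxybenzaldehyde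
Product: 16 3,4-bis(benzyloxy)-2-[(triisopropylsilyl)oxy]benzaldehyde
Conditions: i-Pr3SiOTf, 2,6-lutidine, CH2Cl2, 0 °C → rt
Reagents that add atoms: triisopropylsilyl triflate, CC(C)[Si](C(C)C)(C(C)C)OS(=O)(=O)C(F)(F)F
Why: A silyl triflate silylates the flanked phenol. The bulky triisopropylsilyl ether withstands the alkoxide and ylide steps and is removed by fluoride at the end.

Step 12
Reactants: 16 3,4-bis(benzyloxy)-2-[(triisopropylsilyl)oxy]benzaldehyde
Product: 17 ethyl (2E)-3-{3,4-bis(benzyloxy)-2-[(triisopropylsilyl)oxy]phenyl}prop-2-enoate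
Conditions: (EtO)2P(O)CH2CO2Et, LiCl, DBU, MeCN, rt
Reagents that add atoms: triethyl phosphonoacetate, CCOC(=O)CP(=O)(OCC)OCC
Why: Horner–Wadsworth–Emmons olefination under Masamune–Roush conditions is E-selective, and its mild base spares the aryl silyl ether.

Step 13
Reactants: 17 ethyl (2E)-3-{3,4-bis(benzyloxy)-2-[(triisopropylsilyl)oxy]phenyl}prop-2-enoate
Product: 18 (2E)-3-{3,4-bis(benzyloxy)-2-[(triisopropylsilyl)oxy]phenyl}prop-2-en-1-ol
Conditions: i-Bu2AlH (2.2 equiv), CH2Cl2, −78 °C; aq potassium sodium tartrate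
Reagents that add atoms: none
Why: 1,2-Reduction of the enoate by the aluminium hydride gives the allylic alcohol and leaves the alkene geometry unchanged.

Step 14
Reactants: 18 (2E)-3-{3,4-bis(benzyloxy)-2-[(triisopropylsilyl)oxy]phenyl}prop-2-en-1-ol
Product: 19 tert-butyl (2E)-3-{3,4-bis(benzyloxy)-2-[(triisopropylsilyl)oxy]phenyl}prop-2-en-1-yl carbonate
Conditions: Boc2O, DMAP (cat.), CH2Cl2, 0 °C → rt
Reagents that add atoms: di-tert-butyl dicarbonate, CC(C)(C)OC(=O)OC(=O)OC(C)(C)C
Why: Acylation gives the tert-butyl carbonate, whose leaving group releases only the poorly nucleophilic tert-butoxide and so does not compete in step 15.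

Step 15
Reactants: 13 (2R,3R,4R)-3,7,8-tris(benzyloxy)-2-[4-(benzyloxy)phenyl]chroman-4-ol; 19 tert-butyl (2E)-3-{3,4-bis(benzyloxy)-2-[(triisopropylsilyl)oxy]phenyl}prop-2-en-1-yl carbonate
Product: 21 (2R,3R,4R)-3,7,8-tris(benzyloxy)-2-[4-(benzyloxy)phenyl]-4-{[(1S)-1-{3,4-bis(benzyloxy)-2-[(triisopropylsilyl)oxy]phenyl}prop-2-en-1-yl]oxy}chromane, via copper alkoxide 20 (not isolated)
Conditions: 13, LiN(SiMe3)2, THF, 0 °C; CuI; then 19 (1.3 equiv), [Ir(cod)Cl]2 (2 mol %), (Sa,Sc,Sc)-O,O'-(1,1'-binaphthyl-2,2'-diyl) N,N-bis(1-phenylethyl)phosphoramidite (4 mol %, preactivated with n-PrNH2), THF, rt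
Reagents that add atoms: none
Why: Iridium-catalysed asymmetric allylic etherification with a copper alkoxide of a secondary alcohol gives the branched ether. The catalyst decides which face of the allyl unit is attacked and so sets C4' (S), and C4 is retained because the O–H bond of 13 reacts and not its C–O bond.

Step 16
Reactants: 21 (2R,3R,4R)-3,7,8-tris(benzyloxy)-2-[4-(benzyloxy)phenyl]-4-{[(1S)-1-{3,4-bis(benzyloxy)-2-[(triisopropylsilyl)oxy]phenyl}prop-2-en-1-yl]oxy}chromane
Product: 23 (2R)-2-{3,4-bis(benzyloxy)-2-[(triisopropylsilyl)oxy]phenyl}-2-{[(2R,3R,4R)-3,7,8-tris(benzyloxy)-2-[4-(benzyloxy)phenyl]chroman-4-yl]oxy}acetaldehyde, via ozonide 22 (not isolated)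
Conditions: O3, CH2Cl2, −78 °C (Sudan Red 7B end point); then PPh3, −78 °C → rt; used at once
Reagents that add atoms: ozone, [O-][O+]=O
Why: Ozonolysis with reductive work-up turns the vinyl group into the formyl group without acid or base, so the alpha-aryl alpha-alkoxy centre is not epimerised (its descriptor changes from S to R only because of the priority rules). The dye end point keeps ozone away from the alkoxyarenes.

Step 17
Reactants: 24 1-(benzyloxy)-4-(chloromethyl)benzene
Product: 25 [4-(benzyloxy)benzyl]dimethylsulfonium tetrafluoroborate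
Conditions: Me2S (3 equiv), NaBF4, acetone, rt
Reagents that add atoms: dimethyl sulfide, CSC; sodium tetrafluoroborate, [Na+].F[B-](F)(F)F
Why: S-Alkylation of the sulfide by the activated benzylic chloride; precipitation of NaCl drives the anion exchange to the non-nucleophilic tetrafluoroborate.

Step 18
Reactants: 23 (2R)-2-{3,4-bis(benzyloxy)-2-[(triisopropylsilyl)oxy]phenyl}-2-{[(2R,3R,4R)-3,7,8-tris(benzyloxy)-2-[4-(benzyloxy)phenyl]chroman-4-yl]oxy}acetaldehyde; 25 [4-(benzyloxy)benzyl]dimethylsulfonium tetrafluoroborate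
Product: 27 (2R,3R,4R)-3,7,8-tris(benzyloxy)-2-[4-(benzyloxy)phenyl]-4-{(R)-{3,4-bis(benzyloxy)-2-[(triisopropylsilyl)oxy]phenyl}[(2S,3R)-3-(4-benzyloxyphenyl)oxiran-2-yl]methoxy}chromane (trans oxirane), via sulfonium ylide 26 (not isolated)
Conditions: 25 (1.5 equiv), KN(SiMe3)2 (1.4 equiv), THF, −78 °C, 30 min; then 23, −78 → −40 °C
Reagents that add atoms: none
Why: Ylide 26, preformed with a slight deficit of base so that no free amide meets the aldehyde, adds to the formyl carbon of 23 to give a betaine, and the anti betaine closes by 3-exo-tet displacement of dimethyl sulfide by the alkoxide; this forms C2'–C3' and the C2'–O bond of the oxirane. The closest known reaction type is the Corey–Chaykovsky epoxidation of aldehydes, alpha-alkoxy aldehydes included, with semi-stabilised benzylic sulfonium ylides, which is trans-selective. C3' is controlled by the C4' stereocentre through the polar Felkin–Anh arrangement: the C4'–O bond stands anti to the incoming ylide and the ylide passes the hydrogen, which puts O3' anti to O4' in the extended chain, the relationship that becomes 3,4-cis in the ring. C2' is controlled by the reversal of the syn betaine, which is easier with a potassium counter-ion, so the trans oxirane should dominate; this centre is in any case reopened in step 19. The step needs facial selectivity at the aldehyde and retention of C4'; the first rests on the large difference between the ether oxygen and the hydrogen on C4' and on the absence of a chelating cation (KBF4 is insoluble in THF), the second on the low temperature, the preformed ylide and the speed of carbonyl addition relative to enolisation. The aryl triisopropylsilyl ether is too hindered to move to the betaine alkoxide, and no other group of 23 reacts with the ylide.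

Step 19
Reactants: 27 (2R,3R,4R)-3,7,8-tris(benzyloxy)-2-[4-(benzyloxy)phenyl]-4-{(R)-{3,4-bis(benzyloxy)-2-[(triisopropylsilyl)oxy]phenyl}[(2S,3R)-3-(4-benzyloxyphenyl)oxiran-2-yl]methoxy}chromane
Product: 29 (2R,3R,4R)-3,7,8-tris(benzyloxy)-2-[4-(benzyloxy)phenyl]-4-{[(2S,3R,4R)-7,8-bis(benzyloxy)-2-[4-(benzyloxy)phenyl]-3-hydroxychroman-4-yl]oxy}chromane, via epoxy phenol 28 (not isolated)
Conditions: Bu4NF/AcOH (1:1), THF, 0 °C; aqueous work-up; then pyridinium p-toluenesulfonate (10 mol %), CH2Cl2, 0 °C → rt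
Reagents that add atoms: none
Why: Buffered fluoride frees O1' as the neutral phenol, and mild acid then activates the oxirane, whose benzylic C2'–O bond is weakened by the 4-benzyloxyphenyl group. O1' opens it at C2' in the 6-endo sense, as in the acid-mediated cyclisation of 2-hydroxyaryl epoxides to 2,3-trans-flavan-3-ols. Attack with inversion, or collapse of an ion pair to the ring with 2-aryl and 3-OH both equatorial, gives C2' (S); C3' and C4' are not touched.

Step 20
Reactants: 29 (2R,3R,4R)-3,7,8-tris(benzyloxy)-2-[4-(benzyloxy)phenyl]-4-{[(2S,3R,4R)-7,8-bis(benzyloxy)-2-[4-(benzyloxy)phenyl]-3-hydroxychroman-4-yl]oxy}chromane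
Product: 30 (2R,3R,4R)-2-(4-hydroxyphenyl)-4-{[(2S,3R,4R)-3,7,8-trihydroxy-2-(4-hydroxyphenyl)chroman-4-yl]oxy}chromane-3,7,8-triol (CNP0241481.1)
Conditions: H2 (1 atm), Pd(OH)2/C, THF/MeOH (degassed), rt; filtration under argon
Reagents that add atoms: none
Why: Hydrogenolysis of the six aryl benzyl ethers and the one alkyl benzyl ether under neutral conditions. The hindered secondary bis-benzylic ether and the C2–O1 bonds should be cleaved much more slowly than primary O-benzyl groups in the absence of acid, and no stereocentre is involved.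

## Compound list

1 | 1-(2,3,4-trihydroxyphenyl)ethanone (gallacetophenone) | CC(=O)c1ccc(O)c(O)c1O | starting material
2 | 1-[3,4-bis(benzyloxy)-2-hydroxyphenyl]ethanone | CC(=O)c1ccc(OCc2ccccc2)c(OCc2ccccc2)c1O | intermediate
3 | (E)-1-[3,4-bis(benzyloxy)-2-hydroxyphenyl]-3-(dimethylamino)prop-2-en-1-one (enaminone, formed in the flask) | CN(C)/C=C/C(=O)c1ccc(OCc2ccccc2)c(OCc2ccccc2)c1O | intermediate
4 | 7,8-bis(benzyloxy)-4H-chromen-4-one | O=c1ccoc2c(OCc3ccccc3)c(OCc3ccccc3)ccc12 | intermediate
5 | [4-(benzyloxy)phenyl]boronic acid | OB(O)c1ccc(OCc2ccccc2)cc1 | starting material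
6 | (2S)-7,8-bis(benzyloxy)-2-[4-(benzyloxy)phenyl]chroman-4-one | C(c1ccccc1)Oc1ccc(cc1)[C@H]1Oc2c(OCc3ccccc3)c(OCc3ccccc3)ccc2C(=O)C1 | intermediate
7 | {[(2S)-7,8-bis(benzyloxy)-2-[4-(benzyloxy)phenyl]-2H-chromen-4-yl]oxy}(tert-butyl)dimethylsilane | C(c1ccccc1)Oc1ccc(cc1)[C@H]1Oc2c(OCc3ccccc3)c(OCc3ccccc3)ccc2C(O[Si](C)(C)C(C)(C)C)=C1 | intermediate
8 | C3 monoalkylborane from 7, boron trans to the 2-aryl group and trans to the 4-silyloxy group (formed in the flask) | C(c1ccccc1)Oc1ccc(cc1)[C@H]1Oc2c(OCc3ccccc3)c(OCc3ccccc3)ccc2[C@@H](O[Si](C)(C)C(C)(C)C)[C@@H]1B | intermediate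
9 | (2R,3R,4R)-7,8-bis(benzyloxy)-2-[4-(benzyloxy)phenyl]-4-[(tert-butyldimethylsilyl)oxy]chroman-3-ol (2,3-trans-3,4-trans) | C(c1ccccc1)Oc1ccc(cc1)[C@H]1Oc2c(OCc3ccccc3)c(OCc3ccccc3)ccc2[C@@H](O[Si](C)(C)C(C)(C)C)[C@@H]1O | intermediate
10 | (2R,4R)-7,8-bis(benzyloxy)-2-[4-(benzyloxy)phenyl]-4-[(tert-butyldimethylsilyl)oxy]chroman-3-one (2,4-cis) | C(c1ccccc1)Oc1ccc(cc1)[C@H]1Oc2c(OCc3ccccc3)c(OCc3ccccc3)ccc2[C@@H](O[Si](C)(C)C(C)(C)C)C1=O | intermediate
11 | (2R,3S,4R)-7,8-bis(benzyloxy)-2-[4-(benzyloxy)phenyl]-4-[(tert-butyldimethylsilyl)oxy]chroman-3-ol (all-cis) | C(c1ccccc1)Oc1ccc(cc1)[C@H]1Oc2c(OCc3ccccc3)c(OCc3ccccc3)ccc2[C@@H](O[Si](C)(C)C(C)(C)C)[C@H]1O | intermediate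
12 | tert-butyl{[(2R,3S,4R)-3,7,8-tris(benzyloxy)-2-[4-(benzyloxy)phenyl]chroman-4-yl]oxy}dimethylsilane (all-cis) | C(c1ccccc1)Oc1ccc(cc1)[C@H]1Oc2c(OCc3ccccc3)c(OCc3ccccc3)ccc2[C@@H](O[Si](C)(C)C(C)(C)C)[C@H]1OCc1ccccc1 | intermediate
13 | (2R,3R,4R)-3,7,8-tris(benzyloxy)-2-[4-(benzyloxy)phenyl]chroman-4-ol (all-cis) | C(c1ccccc1)Oc1ccc(cc1)[C@H]1Oc2c(OCc3ccccc3)c(OCc3ccccc3)ccc2[C@@H](O)[C@H]1OCc1ccccc1 | intermediate
14 | 2,3,4-trihydroxybenzaldehyde | O=Cc1ccc(O)c(O)c1O | starting material
15 | 3,4-bis(benzyloxy)-2-hydroxybenzaldehyde | O=Cc1ccc(OCc2ccccc2)c(OCc2ccccc2)c1O | intermediate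
16 | 3,4-bis(benzyloxy)-2-[(triisopropylsilyl)oxy]benzaldehyde | O=Cc1ccc(OCc2ccccc2)c(OCc2ccccc2)c1O[Si](C(C)C)(C(C)C)C(C)C | intermediate
17 | ethyl (2E)-3-{3,4-bis(benzyloxy)-2-[(triisopropylsilyl)oxy]phenyl}prop-2-enoate | CCOC(=O)/C=C/c1ccc(OCc2ccccc2)c(OCc2ccccc2)c1O[Si](C(C)C)(C(C)C)C(C)C | intermediate
18 | (2E)-3-{3,4-bis(benzyloxy)-2-[(triisopropylsilyl)oxy]phenyl}prop-2-en-1-ol | OC/C=C/c1ccc(OCc2ccccc2)c(OCc2ccccc2)c1O[Si](C(C)C)(C(C)C)C(C)C | intermediate
19 | tert-butyl (2E)-3-{3,4-bis(benzyloxy)-2-[(triisopropylsilyl)oxy]phenyl}prop-2-en-1-yl carbonate | CC(C)(C)OC(=O)OC/C=C/c1ccc(OCc2ccccc2)c(OCc2ccccc2)c1O[Si](C(C)C)(C(C)C)C(C)C | intermediate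
20 | copper alkoxide of 13 (copper on O4, formed in the flask) | C(c1ccccc1)Oc1ccc(cc1)[C@H]1Oc2c(OCc3ccccc3)c(OCc3ccccc3)ccc2[C@@H](O[Cu])[C@H]1OCc1ccccc1 | intermediate
21 | (2R,3R,4R)-3,7,8-tris(benzyloxy)-2-[4-(benzyloxy)phenyl]-4-{[(1S)-1-{3,4-bis(benzyloxy)-2-[(triisopropylsilyl)oxy]phenyl}prop-2-en-1-yl]oxy}chromane | C(c1ccccc1)Oc1ccc(cc1)[C@H]1Oc2c(OCc3ccccc3)c(OCc3ccccc3)ccc2[C@@H](O[C@H](c2ccc(OCc3ccccc3)c(OCc3ccccc3)c2O[Si](C(C)C)(C(C)C)C(C)C)C=C)[C@H]1OCc1ccccc1 | intermediate
22 | secondary ozonide (1,2,4-trioxolane) of the vinyl group of 21, mixture at the ozonide carbon (formed in the flask) | C(c1ccccc1)Oc1ccc(cc1)[C@H]1Oc2c(OCc3ccccc3)c(OCc3ccccc3)ccc2[C@@H](O[C@H](c2ccc(OCc3ccccc3)c(OCc3ccccc3)c2O[Si](C(C)C)(C(C)C)C(C)C)C2OCOO2)[C@H]1OCc1ccccc1 | intermediate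
23 | (2R)-2-{3,4-bis(benzyloxy)-2-[(triisopropylsilyl)oxy]phenyl}-2-{[(2R,3R,4R)-3,7,8-tris(benzyloxy)-2-[4-(benzyloxy)phenyl]chroman-4-yl]oxy}acetaldehyde | C(c1ccccc1)Oc1ccc(cc1)[C@H]1Oc2c(OCc3ccccc3)c(OCc3ccccc3)ccc2[C@@H](O[C@H](c2ccc(OCc3ccccc3)c(OCc3ccccc3)c2O[Si](C(C)C)(C(C)C)C(C)C)C=O)[C@H]1OCc1ccccc1 | intermediate
24 | 1-(benzyloxy)-4-(chloromethyl)benzene | ClCc1ccc(OCc2ccccc2)cc1 | starting material
25 | [4-(benzyloxy)benzyl]dimethylsulfonium tetrafluoroborate | C[S+](C)Cc1ccc(OCc2ccccc2)cc1.F[B-](F)(F)F | intermediate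
26 | dimethylsulfonium [4-(benzyloxy)phenyl]methylide (formed in the flask) | C[S+](C)[CH-]c1ccc(OCc2ccccc2)cc1 | intermediate
27 | (2R,3R,4R)-3,7,8-tris(benzyloxy)-2-[4-(benzyloxy)phenyl]-4-{(R)-{3,4-bis(benzyloxy)-2-[(triisopropylsilyl)oxy]phenyl}[(2S,3R)-3-(4-benzyloxyphenyl)oxiran-2-yl]methoxy}chromane (trans oxirane) | C(c1ccccc1)Oc1ccc(cc1)[C@H]1Oc2c(OCc3ccccc3)c(OCc3ccccc3)ccc2[C@@H](O[C@H](c2ccc(OCc3ccccc3)c(OCc3ccccc3)c2O[Si](C(C)C)(C(C)C)C(C)C)[C@H]2O[C@@H]2c2ccc(OCc3ccccc3)cc2)[C@H]1OCc1ccccc1 | intermediate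
28 | epoxy phenol: 27 with the silyl group replaced by hydrogen on O1' (formed in the flask) | C(c1ccccc1)Oc1ccc(cc1)[C@H]1Oc2c(OCc3ccccc3)c(OCc3ccccc3)ccc2[C@@H](O[C@H](c2ccc(OCc3ccccc3)c(OCc3ccccc3)c2O)[C@H]2O[C@@H]2c2ccc(OCc3ccccc3)cc2)[C@H]1OCc1ccccc1 | intermediate
29 | (2R,3R,4R)-3,7,8-tris(benzyloxy)-2-[4-(benzyloxy)phenyl]-4-{[(2S,3R,4R)-7,8-bis(benzyloxy)-2-[4-(benzyloxy)phenyl]-3-hydroxychroman-4-yl]oxy}chromane | C(c1ccccc1)Oc1ccc(cc1)[C@H]1Oc2c(OCc3ccccc3)c(OCc3ccccc3)ccc2[C@@H](O[C@@H]2c3ccc(OCc4ccccc4)c(OCc4ccccc4)c3O[C@@H](c3ccc(OCc4ccccc4)cc3)[C@@H]2O)[C@H]1OCc1ccccc1 | intermediate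
30 | (2R,3R,4R)-2-(4-hydroxyphenyl)-4-{[(2S,3R,4R)-3,7,8-trihydroxy-2-(4-hydroxyphenyl)chroman-4-yl]oxy}chromane-3,7,8-triol | Oc1ccc([C@H]2Oc3c(ccc(O)c3O)[C@@H](O[C@@H]3c4ccc(O)c(O)c4O[C@@H](c4ccc(O)cc4)[C@@H]3O)[C@H]2O)cc1 | target

## Step count and weakest steps

Total step count: 20. Longest linear sequence: 14 steps (steps 1 to 9, then 15, 16, 18, 19 and 20).

Step 18 (key step). Two processes can spoil it. The first is loss of configuration at C4' by enolisation of the alpha-aryl alpha-alkoxy aldehyde, because the ylide is also a base. The second is poor facial selectivity at the formyl group, if a conformer with the aryl group anti to the nucleophile competes with the polar Felkin–Anh arrangement. A cis/trans mixture at the oxirane is a lesser concern. The fallback avoids the aldehyde altogether. It sets out from 21, which undergoes cross-metathesis with commercial 4-(benzyloxy)styrene under the second-generation Hoveyda–Grubbs catalyst to give the (E)-alkene F1. F1 is then epoxidised with the D-fructose-derived Shi ketone and KHSO5 in buffered MeCN/dimethoxymethane/water at 0 °C. The ketone catalyst chooses the alkene face, so C3' and C2' are set by the reagent and not by C4'. The route is rejoined at 27.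

Step 15. The hindered secondary alkoxide, with a cis benzyloxy group next to it, may attack the allyl complex too slowly. The carbonate would then decay or the linear ether would form. The ortho-silyloxy group on the aryl ring may also lower the diastereoselectivity. The fallback changes the bond-forming event to a carbenoid O–H insertion and sets out from 13 and 16. Aldehyde 16 is converted by Wittig methoxymethylenation into enol ether F2. Oxidation of F2 with pyridinium chlorochromate, [C5H5NH][CrO3Cl], gives methyl arylacetate F3, and diazo transfer (4-acetamidobenzenesulfonyl azide, DBU) gives diazo ester F4. Slow addition of F4 to 13 with Rh2(OAc)4 and a chiral spiro phosphoric acid gives alpha-alkoxy ester F5, with the proton transfer that sets C4' steered by the acid. Reduction of F5 with i-Bu2AlH at −78 °C leads back to the route at 23.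

Step 19. The freed O1' may attack C3' in the 5-exo sense and give a dihydrobenzofuran. The activated oxirane may undergo a hydride shift to a ketone, and the acid may ionise the bridging ether at C4. The fallback removes the 5-exo path by tying up O3' and sets out from 27. The oxirane is hydrolysed with Sc(OTf)3 (cat.) in aqueous THF to diol F6 (epimers at C2'), and Bu4NF frees the phenol to give F7. Triethyl orthoformate with pyridinium p-toluenesulfonate converts the diol into a cyclic orthoformate, which ionises at C2' and is closed by O1' to the 2,3-trans 3'-O-formate F8. K2CO3 in MeOH removes the formyl group and the route is rejoined at 29.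

Step 5. The beta-silyloxy borane may eliminate to the flav-3-ene, some borane may add on the face of the 2-aryl group, and the silyl group may shift to O3 during the basic oxidation. The fallback sets C3 by an SN2 inversion and C4 by a ketone reduction and sets out from 7. Rubottom oxidation (dimethyldioxirane, then Bu4NF/AcOH) gives the trans 3-hydroxyflavanone F9. Mitsunobu reaction with benzoic acid inverts C3 to the cis benzoate F10. NaBH4 at −40 °C, attacking anti to the axial acyloxy group, gives the all-cis alcohol F11. Silylation (t-BuMe2SiOTf, 2,6-lutidine) gives F12, and i-Bu2AlH at −78 °C removes the benzoate. The route is rejoined at 11.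

Step 16. Ozone may attack the electron-rich alkoxyarenes once the alkene is consumed, and the aldehyde may epimerise if the work-up is slow. The fallback replaces ozone by a two-stage cleavage and sets out from 21. Dihydroxylation with OsO4 (cat.) and N-methylmorpholine N-oxide gives diol F13, and NaIO4 in buffered aqueous THF cleaves it. The route is rejoined at 23.

## Further compounds

F1 | step 18 | (2R,3R,4R)-3,7,8-tris(benzyloxy)-2-[4-(benzyloxy)phenyl]-4-{[(1S,2E)-1-{3,4-bis(benzyloxy)-2-[(triisopropylsilyl)oxy]phenyl}-3-[4-(benzyloxy)phenyl]prop-2-en-1-yl]oxy}chromane | C(c1ccccc1)Oc1ccc(cc1)[C@H]1Oc2c(OCc3ccccc3)c(OCc3ccccc3)ccc2[C@@H](O[C@H](c2ccc(OCc3ccccc3)c(OCc3ccccc3)c2O[Si](C(C)C)(C(C)C)C(C)C)/C=C/c2ccc(OCc3ccccc3)cc2)[C@H]1OCc1ccccc1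
F2 | step 15 | 1,2-bis(benzyloxy)-4-(2-methoxyethenyl)-3-[(triisopropylsilyl)oxy]benzene (E/Z mixture) | COC=Cc1ccc(OCc2ccccc2)c(OCc2ccccc2)c1O[Si](C(C)C)(C(C)C)C(C)C
F3 | step 15 | methyl 2-{3,4-bis(benzyloxy)-2-[(triisopropylsilyl)oxy]phenyl}acetate | COC(=O)Cc1ccc(OCc2ccccc2)c(OCc2ccccc2)c1O[Si](C(C)C)(C(C)C)C(C)C
F4 | step 15 | methyl 2-{3,4-bis(benzyloxy)-2-[(triisopropylsilyl)oxy]phenyl}-2-diazoacetate | COC(=O)C(=[N+]=[N-])c1ccc(OCc2ccccc2)c(OCc2ccccc2)c1O[Si](C(C)C)(C(C)C)C(C)C
F5 | step 15 | methyl (2R)-2-{3,4-bis(benzyloxy)-2-[(triisopropylsilyl)oxy]phenyl}-2-{[(2R,3R,4R)-3,7,8-tris(benzyloxy)-2-[4-(benzyloxy)phenyl]chroman-4-yl]oxy}acetate | C(c1ccccc1)Oc1ccc(cc1)[C@H]1Oc2c(OCc3ccccc3)c(OCc3ccccc3)ccc2[C@@H](O[C@H](c2ccc(OCc3ccccc3)c(OCc3ccccc3)c2O[Si](C(C)C)(C(C)C)C(C)C)C(=O)OC)[C@H]1OCc1ccccc1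
F6 | step 19 | diol from hydrolysis of the oxirane of 27 (hydroxyls on C2' and C3', epimers at C2', silyl ether kept) | C(c1ccccc1)Oc1ccc(cc1)[C@H]1Oc2c(OCc3ccccc3)c(OCc3ccccc3)ccc2[C@@H](O[C@H](c2ccc(OCc3ccccc3)c(OCc3ccccc3)c2O[Si](C(C)C)(C(C)C)C(C)C)[C@@H](O)C(O)c2ccc(OCc3ccccc3)cc2)[C@H]1OCc1ccccc1
F7 | step 19 | phenol diol: F6 with the silyl group replaced by hydrogen on O1' | C(c1ccccc1)Oc1ccc(cc1)[C@H]1Oc2c(OCc3ccccc3)c(OCc3ccccc3)ccc2[C@@H](O[C@H](c2ccc(OCc3ccccc3)c(OCc3ccccc3)c2O)[C@@H](O)C(O)c2ccc(OCc3ccccc3)cc2)[C@H]1OCc1ccccc1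
F8 | step 19 | 3'-O-formate of 29 | C(c1ccccc1)Oc1ccc(cc1)[C@H]1Oc2c(OCc3ccccc3)c(OCc3ccccc3)ccc2[C@@H](O[C@@H]2c3ccc(OCc4ccccc4)c(OCc4ccccc4)c3O[C@@H](c3ccc(OCc4ccccc4)cc3)[C@@H]2OC=O)[C@H]1OCc1ccccc1
F9 | step 5 | (2R,3R)-7,8-bis(benzyloxy)-2-[4-(benzyloxy)phenyl]-3-hydroxychroman-4-one (2,3-trans) | C(c1ccccc1)Oc1ccc(cc1)[C@H]1Oc2c(OCc3ccccc3)c(OCc3ccccc3)ccc2C(=O)[C@@H]1O
F10 | step 5 | (2R,3S)-7,8-bis(benzyloxy)-2-[4-(benzyloxy)phenyl]-4-oxochroman-3-yl benzoate (2,3-cis) | C(c1ccccc1)Oc1ccc(cc1)[C@H]1Oc2c(OCc3ccccc3)c(OCc3ccccc3)ccc2C(=O)[C@H]1OC(=O)c1ccccc1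
F11 | step 5 | (2R,3R,4R)-7,8-bis(benzyloxy)-2-[4-(benzyloxy)phenyl]-4-hydroxychroman-3-yl benzoate (all-cis) | C(c1ccccc1)Oc1ccc(cc1)[C@H]1Oc2c(OCc3ccccc3)c(OCc3ccccc3)ccc2[C@@H](O)[C@H]1OC(=O)c1ccccc1
F12 | step 5 | (2R,3S,4R)-7,8-bis(benzyloxy)-2-[4-(benzyloxy)phenyl]-4-[(tert-butyldimethylsilyl)oxy]chroman-3-yl benzoate (all-cis) | C(c1ccccc1)Oc1ccc(cc1)[C@H]1Oc2c(OCc3ccccc3)c(OCc3ccccc3)ccc2[C@@H](O[Si](C)(C)C(C)(C)C)[C@H]1OC(=O)c1ccccc1
F13 | step 16 | diol from dihydroxylation of the vinyl group of 21 (epimers at the secondary carbinol) | C(c1ccccc1)Oc1ccc(cc1)[C@H]1Oc2c(OCc3ccccc3)c(OCc3ccccc3)ccc2[C@@H](O[C@H](c2ccc(OCc3ccccc3)c(OCc3ccccc3)c2O[Si](C(C)C)(C(C)C)C(C)C)C(O)CO)[C@H]1OCc1ccccc1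
A1 | alternative 1 | 2,3-bis(benzyloxy)phenol | Oc1cccc(OCc2ccccc2)c1OCc1ccccc1
A2 | alternative 1 | (2S,3R)-3-[4-(benzyloxy)phenyl]oxirane-2-carbaldehyde | O=C[C@H]1O[C@@H]1c1ccc(OCc2ccccc2)cc1
A3 | alternative 1 | (2S,3R,4R)-7,8-bis(benzyloxy)-2-(4-benzyloxyphenyl)chroman-3,4-diol | O[C@@H]1c2ccc(OCc5ccccc5)c(OCc5ccccc5)c2O[C@@H](c2ccc(OCc5ccccc5)cc2)[C@@H]1O
A4 | alternative 2 | 2,3-dihydrofuran | C1=COCC1
A5 | alternative 2 | 3,4-bis(benzyloxy)-2-[(tert-butyldimethylsilyl)oxy]phenyl trifluoromethanesulfonate | CC(C)(C)[Si](C)(C)Oc1c(OCc2ccccc2)c(OCc2ccccc2)ccc1OS(=O)(=O)C(F)(F)F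
A6 | alternative 2 | (2S,5S)-2,5-bis[2-(tert-butyldimethylsilyloxy)-3,4-bis(benzyloxy)phenyl]-2,5-dihydrofuran | CC(C)(C)[Si](C)(C)Oc1c(OCc2ccccc2)c(OCc2ccccc2)ccc1[C@H]3O[C@H](c4ccc(OCc2ccccc2)c(OCc2ccccc2)c4O[Si](C)(C)C(C)(C)C)C=C3
A7 | alternative 3 | open-chain bis(aryl bromide) diol: the octa-O-benzyl ether A8 with each O1–C8a bond replaced by a free benzylic hydroxyl and an aryl bromide | c5ccccc5COc1ccc([C@@H](O)[C@H](OCc5ccccc5)[C@H](O[C@H](c4ccc(OCc5ccccc5)c(OCc5ccccc5)c4Br)[C@@H](OCc5ccccc5)[C@@H](O)c4ccc(OCc5ccccc5)cc4)c2ccc(OCc5ccccc5)c(OCc5ccccc5)c2Br)cc1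
A8 | alternative 3 | octa-O-benzyl ether of the target | c5ccccc5COc1ccc([C@H]2Oc3c(ccc(OCc5ccccc5)c3OCc5ccccc5)[C@@H](O[C@@H]3c4ccc(OCc5ccccc5)c(OCc5ccccc5)c4O[C@@H](c4ccc(OCc5ccccc5)cc4)[C@@H]3OCc5ccccc5)[C@H]2OCc5ccccc5)cc1
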